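**Plan**
- Retrosynthesis cuts, in order: the S–CH2 bond of the thioacetate (bromide/thioacetate SN2), the O–CH3 bond of a phenol methyl ether, the anilide N–C(=O) bond, and last the C2–C3 and C4–C5 bonds of the pyridine.
- Enabling feature: the pyridine carries CH3 on C2, the aryl group on C4 and only hydrogen on C3, C5 and C6. C2–N1–C6–C5 therefore map onto C3–N4–C5–C6 of 3-methyl-1,2,4-triazine, and C3–C4 onto the CH3 and C=O carbons of an aryl methyl ketone.
- Forward: 3-methoxy-2-nitrobenzoic acid is homologated to the aryl methyl ketone by the malonate route; the triazine is assembled from acetamidine, hydrazine and glyoxal.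
- The pyridine, the only ring built, is closed onto the existing benzene ring by enamine–triazine cycloaddition with loss of N2 and pyrrolidine.
- The chain is joined last: nitro reduction, N-acylation with 13-bromotridecanoyl chloride, O-demethylation, bromide-to-thioacetate exchange.
- Stereochemistry: the target has no stereocentre and no configured double bond, so nothing has to be set.

Key step: step 5

Remark: pyrrolidine in step 5 is used substoichiometrically and is released again on aromatisation, so it is treated as a catalyst; 3-methyl-1,2,4-triazine is made in step 4 and not assumed to be purchasable.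

**Route**

Step 1
Reactants: 1 3-methoxy-2-nitrobenzoic acid
Product: 2 3-methoxy-2-nitrobenzoyl chloride
Conditions: (COCl)2, DMF (cat.), CH2Cl2, 0 °C to rt; evaporated and used crude
Reagents that add atoms: oxalyl chloride, O=C(Cl)C(=O)Cl
Why: Acyl chloride formation through the DMF-derived chloroiminium (Vilsmeier-type) activator runs at room temperature, so the heat-sensitive ortho-nitrobenzoyl chloride is never distilled and the nitro and ether groups stay untouched.

Step 2
Reactants: 2 3-methoxy-2-nitrobenzoyl chloride; 3 diethyl malonate
Product: 4 diethyl 2-(3-methoxy-2-nitrobenzoyl)propanedioate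
Conditions: MgCl2, Et3N, MeCN, 0 °C to rt; then 1 M HCl
Reagents that add atoms: none
Why: C-acylation of the magnesium enolate of a malonate under soft-enolisation conditions (MgCl2/Et3N malonate acylation) should stop at the monoacyl stage, because the product is held as a stable magnesium chelate until the acidic work-up.

Step 3
Reactants: 4 diethyl 2-(3-methoxy-2-nitrobenzoyl)propanedioate
Product: 6 1-(3-methoxy-2-nitrophenyl)ethan-1-one, via beta-keto acid 5 (not isolated)
Conditions: AcOH/H2O/H2SO4, reflux
Reagents that add atoms: none
Why: Acid-catalysed ester hydrolysis with twofold decarboxylation, the last one through beta-keto acid 5, is the classical malonate route to ortho-nitroacetophenones and avoids methyl organometallics that would attack the nitro group.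

Step 4
Reactants: 7 acetamidine hydrochloride; 8 glyoxal (40% aqueous solution)
Product: 10 3-methyl-1,2,4-triazine, via acetamidrazone hydrochloride 9 (not isolated)
Conditions: N2H4·H2O, EtOH, 0 °C, N2 purge; then 40% aq. glyoxal, NaHCO3, H2O, 0 °C to rt
Reagents that add atoms: hydrazine monohydrate, NN.O
Why: Exchange of the amidine NH2 for hydrazine gives the amidrazone, whose two terminal nitrogen atoms condense with the two aldehyde groups of glyoxal (amidrazone–1,2-dicarbonyl cyclocondensation, the standard 1,2,4-triazine synthesis), and a symmetrical dialdehyde allows no regioisomer.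

Step 5
Reactants: 6 1-(3-methoxy-2-nitrophenyl)ethan-1-one; 10 3-methyl-1,2,4-triazine
Product: 14 4-(3-methoxy-2-nitrophenyl)-2-methylpyridine, via pyrrolidine enamine 11 (not isolated), via bicyclic cycloadduct 12 (not isolated), via aminodihydropyridine 13 (not isolated)
Conditions: 10 (1.5 equiv), pyrrolidine (0.5 equiv), 4 Å MS, PhMe, 100 °C, sealed tube
Reagents that add atoms: none
Why: Pyrrolidine condenses with ketone 6 to enamine 11 (water is taken up by the sieves), and the electron-rich enamine adds to the electron-poor azadiene of 10 across C3 and C6 in an inverse-electron-demand Diels–Alder reaction, the known pyridine synthesis from 1,2,4-triazines and ketone enamines in its in situ enamine form. The pyridine ring is thus closed by an intermolecular [4+2] cycloaddition that makes the C2–C3 and C4–C5 bonds in one operation; adduct 12 then expels N2 by retro-[4+2] to give 13, and 1,2-elimination of pyrrolidine aromatises the ring and returns the amine to the cycle. No stereocentre remains in 14, because the sp3 centres of 12 and 13 are erased on aromatisation. The selectivity needed is regiochemical (4-aryl-2-methyl, not 3-aryl-2-methyl) together with addition across C3/C6 and not N2/C5: the nucleophilic CH2 terminus of the enamine bonds to the amidine-like C3, as is general for enamines and 1,2,4-triazines, and sterics act in the same sense, since the unsubstituted CH2 meets the methyl-bearing C3 while the crowded amino(aryl) carbon meets the unsubstituted C6. The nitro and methoxy groups are spectators, the ortho-nitro group making the carbonyl more electrophilic for enamine formation, and heating offsets the deactivation of the triazine by its donor methyl group.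

Step 6
Reactants: 14 4-(3-methoxy-2-nitrophenyl)-2-methylpyridine
Product: 15 2-methoxy-6-(2-methylpyridin-4-yl)aniline
Conditions: H2 (1 atm), 10% Pd/C, EtOH/EtOAc, rt
Reagents that add atoms: none
Why: Catalytic hydrogenation of an aromatic nitro group over Pd/C is reliable at atmospheric pressure, where the pyridine ring and the aryl methyl ether are not reduced.

Step 7
Reactants: 16 13-bromotridecanoic acid
Product: 17 13-bromotridecanoyl chloride
Conditions: (COCl)2, DMF (cat.), CH2Cl2, 0 °C to rt; evaporated and used crude
Reagents that add atoms: oxalyl chloride, O=C(Cl)C(=O)Cl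
Why: Acyl chloride formation with oxalyl chloride and catalytic DMF leaves the primary alkyl bromide untouched and gives an acylating agent strong enough for a 2,6-disubstituted aniline.

Step 8
Reactants: 15 2-methoxy-6-(2-methylpyridin-4-yl)aniline; 17 13-bromotridecanoyl chloride
Product: 18 13-bromo-N-[2-methoxy-6-(2-methylpyridin-4-yl)phenyl]tridecanamide
Conditions: pyridine, CH2Cl2, 0 °C to rt
Reagents that add atoms: none
Why: Nucleophilic acyl substitution (N-acylation of an aniline by an acyl chloride with pyridine as acid scavenger) should be much faster than any N-alkylation by the primary bromide at this temperature, and the aniline nitrogen is the only site that gives a stable acyl product.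

Step 9
Reactants: 18 13-bromo-N-[2-methoxy-6-(2-methylpyridin-4-yl)phenyl]tridecanamide
Product: 20 13-bromo-N-[2-hydroxy-6-(2-methylpyridin-4-yl)phenyl]tridecanamide, via aryloxydibromoborane 19 (not isolated)
Conditions: BBr3 (4 equiv), CH2Cl2, −78 °C to rt; then H2O
Reagents that add atoms: none
Why: Lewis-acid-mediated aryl methyl ether cleavage with BBr3 (O-complexation, then bromide attack on the methyl group) tolerates the secondary amide, the excess reagent covers the equivalents bound by the pyridine nitrogen and the amide, and halide exchange at the chain end is degenerate because it is already a bromide.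

Step 10
Reactants: 20 13-bromo-N-[2-hydroxy-6-(2-methylpyridin-4-yl)phenyl]tridecanamide
Product: 21 Echinoclathrine B
Conditions: KSAc, DMF, rt
Reagents that add atoms: potassium thioacetate, CC(=O)[S-].[K+]
Why: SN2 displacement of a primary bromide by the soft, weakly basic thioacetate anion is fast in DMF, and since thioacetate does not deprotonate the phenol or the amide, no O- or N-alkylation should compete.

**Compound list**

1 | 3-methoxy-2-nitrobenzoic acid | COc1cccc(C(=O)O)c1[N+](=O)[O-] | starting material
2 | 3-methoxy-2-nitrobenzoyl chloride | COc1cccc(C(=O)Cl)c1[N+](=O)[O-] | intermediate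
3 | diethyl malonate (diethyl propanedioate) | CCOC(=O)CC(=O)OCC | starting material
4 | diethyl 2-(3-methoxy-2-nitrobenzoyl)propanedioate | CCOC(=O)C(C(=O)OCC)C(=O)c1cccc(OC)c1[N+](=O)[O-] | intermediate
5 | 3-(3-methoxy-2-nitrophenyl)-3-oxopropanoic acid (beta-keto acid, not isolated) | COc1cccc(C(=O)CC(=O)O)c1[N+](=O)[O-] | intermediate
6 | 1-(3-methoxy-2-nitrophenyl)ethan-1-one | COc1cccc(C(C)=O)c1[N+](=O)[O-] | intermediate
7 | acetamidine hydrochloride | CC(=N)N.Cl | starting material
8 | glyoxal (40% aqueous solution) | O=CC=O | starting material
9 | acetamidrazone hydrochloride (ethanimidohydrazide hydrochloride, not isolated) | CC(=N)NN.Cl | intermediate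
10 | 3-methyl-1,2,4-triazine | Cc1nnccn1 | intermediate
11 | 1-[1-(3-methoxy-2-nitrophenyl)ethenyl]pyrrolidine (pyrrolidine enamine, not isolated) | C=C(N1CCCC1)c1cccc(OC)c1[N+](=O)[O-] | intermediate
12 | 8-(3-methoxy-2-nitrophenyl)-4-methyl-8-(pyrrolidin-1-yl)-2,3,5-triazabicyclo[2.2.2]octa-2,5-diene (bicyclic cycloadduct, racemic, relative configuration undefined and without consequence, not isolated) | CC12N=NC(C=N1)C(N3CCCC3)(c3cccc(OC)c3[N+](=O)[O-])C2 | intermediate
13 | 4-(3-methoxy-2-nitrophenyl)-2-methyl-4-(pyrrolidin-1-yl)-3,4-dihydropyridine (aminodihydropyridine, racemic, not isolated) | CC1=NC=CC(N2CCCC2)(c2cccc(OC)c2[N+](=O)[O-])C1 | intermediate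
14 | 4-(3-methoxy-2-nitrophenyl)-2-methylpyridine | COc1cccc(-c2ccnc(C)c2)c1[N+](=O)[O-] | intermediate
15 | 2-methoxy-6-(2-methylpyridin-4-yl)aniline | COc1cccc(-c2ccnc(C)c2)c1N | intermediate
16 | 13-bromotridecanoic acid | BrCCCCCCCCCCCCC(=O)O | starting material
17 | 13-bromotridecanoyl chloride | BrCCCCCCCCCCCCC(=O)Cl | intermediate
18 | 13-bromo-N-[2-methoxy-6-(2-methylpyridin-4-yl)phenyl]tridecanamide | BrCCCCCCCCCCCCC(=O)Nc1c(OC)cccc1-c1ccnc(C)c1 | intermediate
19 | 2-(13-bromotridecanamido)-3-(2-methylpyridin-4-yl)phenoxy(dibromo)borane (aryloxydibromoborane, not isolated) | BrCCCCCCCCCCCCC(=O)Nc1c(OB(Br)Br)cccc1-c1ccnc(C)c1 | intermediate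
20 | 13-bromo-N-[2-hydroxy-6-(2-methylpyridin-4-yl)phenyl]tridecanamide | BrCCCCCCCCCCCCC(=O)Nc1c(O)cccc1-c1ccnc(C)c1 | intermediate
21 | Echinoclathrine B, S-{13-[2-hydroxy-6-(2-methylpyridin-4-yl)anilino]-13-oxotridecyl} ethanethioate (achiral) | CC(=O)SCCCCCCCCCCCCC(=O)Nc1c(O)cccc1-c1ccnc(C)c1 | target

**Totals and risks**

Total step count: 10
Longest linear sequence: 8 steps (steps 1, 2, 3, 5, 6, 8, 9, 10)

Steps most likely to fail:

1. Step 5. Enamine formation from the hindered, electron-poor aryl methyl ketone may be slow, and the methyl-deactivated triazine may add sluggishly. Prolonged heating then invites amine addition to the triazine or nucleophilic aromatic substitution by pyrrolidine on the nitroarene. Fallback, setting out from acid 1 and returning at 14: the acid is neutralised with KOH in EtOH to potassium 3-methoxy-2-nitrobenzoate F1. This salt is joined to commercial 4-bromo-2-methylpyridine by a decarboxylative biaryl cross-coupling (Pd(acac)2, CuI, 1,10-phenanthroline, NMP/quinoline, 160 °C), a reaction for which ortho-nitrobenzoates are the best-behaved carboxylates. The biaryl bond is then made directly and the ring-forming step is bypassed.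

2. Step 4. The free amidrazone may self-condense, glyoxal may be consumed by the liberated ammonia, and the volatile, water-soluble triazine may be lost on isolation. Fallback, setting out from glyoxal 8 (with ketone 6 as partner) and returning at 14: glyoxal is condensed with commercial S-methylisothiosemicarbazide hydroiodide (NaHCO3, ice-water) to the crystalline, easily handled 3-(methylsulfanyl)-1,2,4-triazine F2. Under the conditions of step 5 this triazine should react with enamine 11 through bicyclic cycloadduct F3 and aminodihydropyridine F4, neither isolated, to 4-(3-methoxy-2-nitrophenyl)-2-(methylsulfanyl)pyridine F5. The methylsulfanyl group is then exchanged for methyl by palladium-catalysed thioether cross-coupling with MeZnCl (Pd(OAc)2, SPhos, THF, 50 °C), which the nitro group tolerates.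

3. Step 9. Ether cleavage may stall because the pyridine nitrogen and the amide oxygen sequester the Lewis acid, and forcing it risks cyclodehydration of the ortho-amidophenol to a benzoxazole. Fallback, setting out from aniline 15 and returning at 20: the methyl ether is cleaved before the chain is attached, in refluxing 48% aqueous HBr, where only the ether can react. Neutralisation gives 2-amino-3-(2-methylpyridin-4-yl)phenol F6. Schotten–Baumann acylation with acid chloride 17 (NaHCO3, THF/H2O, 0 °C) is N-selective for an aminophenol and should give 20 without passing through 18 or 19.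

**Further compounds**

F1 | step 5 | potassium 3-methoxy-2-nitrobenzoate | COc1cccc(C(=O)[O-])c1[N+](=O)[O-].[K+]
F2 | step 4 | 3-(methylsulfanyl)-1,2,4-triazine | CSc1nnccn1
F3 | step 4 | 8-(3-methoxy-2-nitrophenyl)-4-(methylsulfanyl)-8-(pyrrolidin-1-yl)-2,3,5-triazabicyclo[2.2.2]octa-2,5-diene (racemic, not isolated) | CSC12N=NC(C=N1)C(N3CCCC3)(c3cccc(OC)c3[N+](=O)[O-])C2
F4 | step 4 | 4-(3-methoxy-2-nitrophenyl)-2-(methylsulfanyl)-4-(pyrrolidin-1-yl)-3,4-dihydropyridine (racemic, not isolated) | CSC1=NC=CC(N2CCCC2)(c2cccc(OC)c2[N+](=O)[O-])C1
F5 | step 4 | 4-(3-methoxy-2-nitrophenyl)-2-(methylsulfanyl)pyridine | COc1cccc(-c2ccnc(SC)c2)c1[N+](=O)[O-]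
F6 | step 9 | 2-amino-3-(2-methylpyridin-4-yl)phenol | Nc1c(O)cccc1-c1ccnc(C)c1
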